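Retrosynthesis (germacrane numbering): the C9 isovalerate and the O8–C12 lactone bond are cut first, which leaves C12 as the methyl of an isopropenyl group; then the C6–C7 bond of the ten-membered ring, the O–C13 bond of a thirteen-membered ether, the C7=C11 alkene and the C8–C9 bond.
Enabling feature: in the ten-membered carbocycle the C6 carbinol sits beside the C5 ketone and the neighbouring C7 carries the C11(=C13H2)–C12 unit. An α-hydroxy ketone with a 2-propenyl group on the next carbon is what a [2,3]-Wittig shift of an α-allyloxy ketone enolate produces, so the carbocycle is traced back to a thirteen-membered ring in which an ether oxygen bridges C6 and C13.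
Forward: (S)-β-citronellene supplies C1–C6, C9, C10, C14 and C15; alkoxyallylboration adds C7/C8; cross-metathesis with methacrolein adds C11–C13; a Williamson reaction closes the thirteen-membered ether; the [2,3] shift contracts it to the ten-membered ring; the lactone ring is closed last, before the ester is put on.
Stereochemistry: C4 comes from citronellene, C8 and C9 from the reagent-controlled syn alkoxyallylboration, C10 from the C9-hydroxyl-directed epoxidation and hydride opening, C6 and C7 from the key step (E alkene geometry and the C8 stereocentre).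

Key step: step 15

Remark on numbering: germacrane locants are used for all intermediates (C1–C3 ring CH2, C4 CH(CH3), C5 ketone carbon, C6 carbinol, C7, C8 lactone carbinol, C9 ester carbinol, C10 tertiary carbinol, C11/C12/C13 lactone alkene, carbonyl and methylene carbons, C14 methyl on C10, C15 methyl on C4). PMB = 4-methoxybenzyl, DMB = 3,4-dimethoxybenzyl, TBS = tert-butyldimethylsilyl, Ipc = isopinocampheyl.
Remark on the chemistry: the C5 carbinol made in step 3 and the acetal carbon made in step 4 are not controlled; the epimers are carried together and converge at ketone 20, so these centres are left open in the SMILES of 7–19.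

Step 1
Reactants: 1 allyl alcohol; 2 4-methoxybenzyl chloride
Product: 3 allyl 4-methoxybenzyl ether
Conditions: NaH, Bu4NI (cat.), THF, 0 °C → rt
Reagents that add atoms: none
Why: Williamson ether synthesis of a primary alkoxide with a benzylic chloride, which is reliable and raises no stereochemical issue.

Step 2
Reactants: 4 (S)-β-citronellene [(3S)-3,7-dimethylocta-1,6-diene]
Product: 6 (2E,6S)-2,6-dimethylocta-2,7-dienal, via allylic alcohol 5 (not isolated)
Conditions: SeO2 (cat.), t-BuOOH, salicylic acid (cat.), CH2Cl2, rt; then MnO2, CH2Cl2, rt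
Reagents that add atoms: tert-butyl hydroperoxide CC(C)(C)OO
Why: The catalytic SeO2/t-BuOOH allylic oxidation (ene reaction followed by a [2,3] shift) should attack only the electron-rich trisubstituted alkene at its E methyl group, and MnO2 then brings alcohol 5 and any enal already formed to the single E enal, the monosubstituted alkene and C4 staying untouched.

Step 3
Reactants: 6 (2E,6S)-2,6-dimethylocta-2,7-dienal
Product: 7 (2E,6S)-7,8-dihydroxy-2,6-dimethyloct-2-enal (C5/C6 diol, both C5 epimers)
Conditions: OsO4 (cat.), N-methylmorpholine N-oxide, acetone–H2O, 0 °C → rt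
Reagents that add atoms: N-methylmorpholine N-oxide C[N+]1([O-])CCOCC1; water O
Why: Upjohn dihydroxylation, in which electrophilic OsO4 should take the isolated terminal alkene in preference to the electron-poor conjugated alkene of the enal; the new C5 centre is uncontrolled and is erased in step 14.

Step 4
Reactants: 7 the C5/C6 diol
Product: 8 (2E,6S)-6-[2-(3,4-dimethoxyphenyl)-1,3-dioxolan-4-yl]-2-methylhept-2-enal (C5/C6 arylidene acetal)
Conditions: 3,4-(MeO)2C6H3CH(OMe)2, pyridinium p-toluenesulfonate (cat.), 4 Å molecular sieves, CH2Cl2, rt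
Reagents that add atoms: 3,4-dimethoxybenzaldehyde dimethyl acetal COc1ccc(cc1OC)C(OC)OC
Why: Acid-catalysed transacetalisation should give the five-membered arylidene acetal (the conjugated aldehyde being far less prone to acetalise), which protects both hydroxyls through the organometallic and hydride steps and can later be opened reductively to free only O6.

Step 5
Reactants: 8 the arylidene acetal enal; 3 allyl 4-methoxybenzyl ether
Product: 10 (3R,4R,5E,9S)-9-[2-(3,4-dimethoxyphenyl)-1,3-dioxolan-4-yl]-3-(4-methoxybenzyloxy)-5-methyldeca-1,5-dien-4-ol (syn adduct with 8R and 9R), via borinate ester 9 (not isolated)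
Conditions: 3, s-BuLi, THF, −78 °C; (−)-Ipc2BOMe; BF3·OEt2; then 8, −78 °C → rt; NaOH, H2O2, rt
Reagents that add atoms: none
Why: Brown asymmetric γ-alkoxyallylboration, in which the Z-alkoxyallylborane adds through a chair Zimmerman–Traxler transition state to give the syn 8,9-relationship and the isopinocampheyl groups derived from (+)-α-pinene direct the attack to the Si face of the aldehyde, which should set 8R and 9R.

Step 6
Reactants: 10 the syn homoallylic alcohol
Product: 11 erythro epoxy alcohol, the (1S,10S)-1,10-epoxide of 10 (C8 and C9 unchanged in space; 8R,9S by the sequence rules)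
Conditions: VO(acac)2 (cat.), t-BuOOH, CH2Cl2, 0 °C → rt
Reagents that add atoms: tert-butyl hydroperoxide CC(C)(C)OO
Why: Hydroxyl-directed vanadium-catalysed epoxidation of the allylic alcohol, in which allylic 1,2-strain from the C14 methyl on C10 favours the erythro epoxy alcohol and so sets C10, while the monosubstituted homoallylic alkene reacts far more slowly.

Step 7
Reactants: 11 the epoxy alcohol
Product: 12 (8R,9S,10R)-9,10-diol with 8-O-PMB, C7 vinyl and C5/C6 arylidene acetal
Conditions: LiAlH4, THF, 0 °C → rt
Reagents that add atoms: none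
Why: SN2 hydride opening of the trisubstituted epoxide at its less substituted carbon C1 leaves the C10–O bond intact, so the tertiary carbinol keeps the configuration set in step 6.

Step 8
Reactants: 12 the 9,10-diol
Product: 13 9,10-O-isopropylidene derivative (acetonide) of 12
Conditions: 2-methoxypropene, pyridinium p-toluenesulfonate (cat.), CH2Cl2, 0 °C
Reagents that add atoms: 2-methoxypropene COC(C)=C
Why: Kinetic acetonide formation by acetal exchange on the 9,10-diol, mild and methanol-poor enough to leave the arylidene acetal alone, masks the secondary and tertiary hydroxyls against the later alkoxide and enolate chemistry.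

Step 9
Reactants: 13 the acetonide; 14 methacrolein
Product: 15 E enal, 13 with the C7 vinyl group turned into C7H=C11(CH3)–C13HO
Conditions: second-generation Hoveyda–Grubbs catalyst [RuCl2(H2IMes)(=CH-C6H4-2-O-i-Pr)] (cat.), methacrolein (excess), CH2Cl2, 40 °C
Reagents that add atoms: none
Why: Olefin cross-metathesis of a terminal alkene with methacrolein, a pairing known to deliver the E-configured 2-methyl enal because the product forms under thermodynamic control and methacrolein homodimerises slowly.

Step 10
Reactants: 15 the E enal
Product: 16 diol with the C13 allylic alcohol, the free primary C6 alcohol and the DMB ether on O5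
Conditions: i-Bu2AlH, CH2Cl2, −78 → 0 °C
Reagents that add atoms: none
Why: i-Bu2AlH reduces the enal in the 1,2-sense and, by coordinating to the less hindered acetal oxygen O6, opens the arylidene acetal reductively so that the benzyl-type ether ends up on the secondary O5 and the primary C6 hydroxyl is set free.

Step 11
Reactants: 16 the diol
Product: 17 C13 allylic chloride with the free C6 alcohol
Conditions: N-chlorosuccinimide, Me2S, CH2Cl2, −25 → 0 °C
Reagents that add atoms: N-chlorosuccinimide O=C1CCC(=O)N1Cl
Why: Corey–Kim chlorination, in which the alkoxysulfonium salt of the allylic alcohol collapses to the primary allylic chloride by SN2 attack of chloride without allylic transposition, whereas the salt of the saturated C6 alcohol only returns the alcohol on aqueous work-up.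

Step 12
Reactants: 17 the hydroxy allylic chloride
Product: 18 thirteen-membered ether (O bridges C6 and C13) with 5-O-DMB, 8-O-PMB, 9,10-acetonide and the E C7=C11 alkene
Conditions: EtMgBr (1.05 equiv), THF, 0 °C; then slow addition into THF–HMPA, 65 °C (final concentration about 0.003 M)
Reagents that add atoms: none
Why: Intramolecular Williamson etherification (13-exo-tet SN2 of the C6 alkoxide on the primary allylic chloride) under high dilution is the established way to close thirteen-membered allylic ethers for Wittig ring contraction, the alkene geometry being retained and the benzyl-type ether on O5 being unable to migrate.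

Step 13
Reactants: 18 the thirteen-membered ether
Product: 19 thirteen-membered ether with the free C5 alcohol
Conditions: DDQ (1.1 equiv), CH2Cl2–pH 7 phosphate buffer, 0 °C
Reagents that add atoms: none
Why: Oxidative debenzylation with DDQ, which cleaves the more electron-rich 3,4-dimethoxybenzyl ether faster than the 4-methoxybenzyl ether, so that one equivalent at 0 °C should free O5 and keep the C8 ether.

Step 14
Reactants: 19 the C5 alcohol
Product: 20 thirteen-membered α-allyloxy ketone (4S,8R,9S,10R; C5 ketone, O bridging C6 and C13, E C7=C11, 8-O-PMB, 9,10-acetonide)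
Conditions: Dess–Martin periodinane, pyridine, CH2Cl2, rt
Reagents that add atoms: none
Why: Dess–Martin oxidation of the secondary alcohol under buffered, non-enolising conditions should give the α-allyloxy ketone without touching the adjacent C4 stereocentre and merges the C5 epimers.

Step 15
Reactants: 20 the thirteen-membered α-allyloxy ketone
Product: 22 (4S,6S,7S,8R,9S,10R)-6-hydroxy-8-(4-methoxybenzyloxy)-9,10-(isopropylidenedioxy)germacr-11(13)-en-5-one, via lithium enolate 21 (not isolated)
Conditions: LiN(i-Pr)2 (1.1 equiv), THF, −78 °C; then −78 → −20 °C; AcOH, THF, −78 °C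
Reagents that add atoms: none
Why: Proposed new method: LiN(i-Pr)2 should remove a C6 proton (a methylene between the carbonyl and the ether oxygen, reached through a lithium chelate) much faster than the hindered C4 methine, and on warming the C6 terminus of lithium enolate 21 attacks C7 through a five-membered envelope transition state (C6, O, C13, C11, C7) while the C13–O bond breaks, which leaves the lithium alkoxide of 22. The closest known reactions are the [2,3]-Wittig ring contraction of thirteen-membered allyl propargyl and diallyl ethers to ten-membered carbocycles and the [2,3]-Wittig shift of open-chain α-allyloxy ketone and ester enolates, the enolate variant not having been run inside a macrocycle. The ten-membered carbocycle is closed by contraction of the thirteen-membered ether ring, the C6–C7 bond forming across the ring while O, C13 and C11 leave the ring path, so no end-to-end cyclisation is needed. C7 is set by the C8 stereocentre, because allylic 1,3-strain with the C12 methyl holds H8 in the alkene plane and C6 adds to the face anti to the C8–O bond, which gives the 7,8-relationship of the target. C6 is set by the E geometry of the C7=C11 alkene together with the outward placement of the acyl carbon C5 in the envelope, the arrangement that gives the trans hydroxyl/isopropenyl pair in the known contractions of E-allylic ethers. The step needs enolisation at C6 and not at C4 (kinetic base, CH2 against CH, full deprotonation so that no ketone is left for proton exchange) and the [2,3] mode in preference to the [3,3] oxy-Claisen mode, which the tight lithium enolate and the need of the [3,3] path to build a quaternary C5 in a nine-membered ring should disfavour.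

Step 16
Reactants: 22 the ten-membered hydroxy ketone
Product: 23 6-O-TBS ether of 22
Conditions: t-BuMe2SiOTf, 2,6-lutidine, CH2Cl2, −78 → −40 °C
Reagents that add atoms: tert-butyldimethylsilyl trifluoromethanesulfonate CC(C)(C)[Si](C)(C)OS(=O)(=O)C(F)(F)F
Why: Silylation of the secondary alcohol with a silyl triflate and a hindered base, fast at low temperature before the ketone can enolise, blocks O6 so that only O8 can lactonise later.

Step 17
Reactants: 23 the silyl ether
Product: 24 allylic alcohol, 23 with the C12 methyl turned into CH2OH (C11=C13H2 retained)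
Conditions: SeO2 (cat.), t-BuOOH, CH2Cl2, rt
Reagents that add atoms: tert-butyl hydroperoxide CC(C)(C)OO
Why: SeO2/t-BuOOH allylic oxidation (ene reaction then [2,3] shift) of the 1,1-disubstituted isopropenyl group should take place at its methyl group C12, the usual outcome for isopropenyl groups on a ring methine, and any enal formed by over-oxidation converges with 24 in step 19.

Step 18
Reactants: 24 the allylic alcohol
Product: 25 diol with free O8 and the C12 allylic alcohol
Conditions: DDQ, CH2Cl2–pH 7 phosphate buffer, 0 °C → rt
Reagents that add atoms: none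
Why: Oxidative cleavage of the 4-methoxybenzyl ether with DDQ frees O8 under conditions that the acetonide, the silyl ether and the ketone tolerate.

Step 19
Reactants: 25 the diol
Product: 28 α-methylene-γ-butyrolactone (12,8-olide) with 6-O-TBS and 9,10-acetonide, via hydroxy enal 26 (not isolated), via lactol 27 (not isolated)
Conditions: TEMPO (cat.), PhI(OAc)2, CH2Cl2, rt
Reagents that add atoms: none
Why: TEMPO/PhI(OAc)2 oxidative lactonisation, in which the primary allylic alcohol is oxidised selectively to enal 26, O8 closes the five-membered lactol 27 by 5-exo-trig addition to the aldehyde and a second oxidation gives the lactone, trans-fused because C7 and C8 are already fixed.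

Step 20
Reactants: 28 the lactone acetonide
Product: 29 9,10-diol of the lactone with 6-O-TBS
Conditions: AcOH–H2O (4:1), 40 °C
Reagents that add atoms: none
Why: Acid-catalysed hydrolysis of the isopropylidene acetal, which the hindered secondary silyl ether, the lactone and the ketone should withstand in aqueous acetic acid.

Step 21
Reactants: 29 the 9,10-diol
Product: 30 9-O-(3-methylbutanoyl) ester with 6-O-TBS
Conditions: isovaleric anhydride, 4-(dimethylamino)pyridine (cat.), pyridine, CH2Cl2, 0 °C → rt
Reagents that add atoms: isovaleric anhydride CC(C)CC(=O)OC(=O)CC(C)C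
Why: Nucleophile-catalysed (Steglich-type) acylation should esterify the secondary C9 hydroxyl while the tertiary C10 hydroxyl does not react under these conditions.

Step 22
Reactants: 30 the silyl-protected ester
Product: 31 CNP0240128.1, (4S,6S,7S,8R,9S,10R)-6,10-dihydroxy-9-(3-methylbutanoyloxy)-5-oxogermacr-11(13)-en-12,8-olide
Conditions: HF·pyridine, pyridine, THF, 0 °C → rt
Reagents that add atoms: none
Why: Fluoride-mediated cleavage of the silyl ether under buffered acidic conditions should spare the ester, the α-methylene lactone and the α-hydroxy ketone and give the target.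

Compound list
1 | allyl alcohol (prop-2-en-1-ol) | C=CCO | starting material
2 | 4-methoxybenzyl chloride | COc1ccc(CCl)cc1 | starting material
3 | allyl 4-methoxybenzyl ether | C=CCOCc1ccc(OC)cc1 | intermediate
4 | (S)-β-citronellene, (3S)-3,7-dimethylocta-1,6-diene | C=C[C@@H](C)CCC=C(C)C | starting material
5 | (2E,6S)-2,6-dimethylocta-2,7-dien-1-ol (not isolated) | C=C[C@@H](C)CC/C=C(\C)CO | intermediate
6 | (2E,6S)-2,6-dimethylocta-2,7-dienal | C=C[C@@H](C)CC/C=C(\C)C=O | intermediate
7 | (2E,6S)-7,8-dihydroxy-2,6-dimethyloct-2-enal (C5 epimers) | OCC(O)[C@@H](C)CC/C=C(\C)C=O | intermediate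
8 | (2E,6S)-6-[2-(3,4-dimethoxyphenyl)-1,3-dioxolan-4-yl]-2-methylhept-2-enal | COc1ccc(cc1OC)C2OCC(O2)[C@@H](C)CC/C=C(\C)C=O | intermediate
9 | O-diisopinocampheylboryl derivative (borinate ester) of 10 (not isolated) | COc1ccc(cc1OC)C2OCC(O2)[C@@H](C)CC/C=C(\C)[C@@H](OB([C@@H]5C[C@@H]6C[C@H]([C@H]5C)C6(C)C)[C@@H]7C[C@@H]8C[C@H]([C@H]7C)C8(C)C)[C@H](OCc3ccc(OC)cc3)C=C | intermediate
10 | (3R,4R,5E,9S)-9-[2-(3,4-dimethoxyphenyl)-1,3-dioxolan-4-yl]-3-(4-methoxybenzyloxy)-5-methyldeca-1,5-dien-4-ol (8R,9R syn adduct) | COc1ccc(cc1OC)C2OCC(O2)[C@@H](C)CC/C=C(\C)[C@@H](O)[C@H](OCc3ccc(OC)cc3)C=C | intermediate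
11 | erythro epoxy alcohol, (1S,10S)-1,10-epoxide of 10 | COc1ccc(cc1OC)C2OCC(O2)[C@@H](C)CC[C@@H]5O[C@@]5(C)[C@@H](O)[C@H](OCc3ccc(OC)cc3)C=C | intermediate
12 | (8R,9S,10R)-9,10-diol with 8-O-PMB, C7 vinyl and C5/C6 arylidene acetal | COc1ccc(cc1OC)C2OCC(O2)[C@@H](C)CCC[C@@](C)(O)[C@@H](O)[C@H](OCc3ccc(OC)cc3)C=C | intermediate
13 | 9,10-acetonide of 12 | COc1ccc(cc1OC)C2OCC(O2)[C@@H](C)CCC[C@@]5(C)OC(C)(C)O[C@H]5[C@H](OCc3ccc(OC)cc3)C=C | intermediate
14 | methacrolein (2-methylprop-2-enal) | C=C(C)C=O | starting material
15 | E enal (C7H=C11(CH3)–C13HO) with 8-O-PMB, 9,10-acetonide and C5/C6 arylidene acetal | COc1ccc(cc1OC)C2OCC(O2)[C@@H](C)CCC[C@@]5(C)OC(C)(C)O[C@H]5[C@H](OCc3ccc(OC)cc3)/C=C(\C)C=O | intermediate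
16 | diol: C13 allylic alcohol, C6 primary alcohol, 5-O-DMB, 8-O-PMB, 9,10-acetonide | OCC(OCc1ccc(OC)c(OC)c1)[C@@H](C)CCC[C@@]2(C)OC(C)(C)O[C@H]2[C@H](OCc3ccc(OC)cc3)/C=C(\C)CO | intermediate
17 | C13 allylic chloride of 16 (C6 alcohol free) | OCC(OCc1ccc(OC)c(OC)c1)[C@@H](C)CCC[C@@]2(C)OC(C)(C)O[C@H]2[C@H](OCc3ccc(OC)cc3)/C=C(\C)CCl | intermediate
18 | thirteen-membered ether (O between C6 and C13), 5-O-DMB, 8-O-PMB, 9,10-acetonide, E C7=C11 | O1CC(OCc4ccc(OC)c(OC)c4)[C@@H](C)CCC[C@@]2(C)OC(C)(C)O[C@H]2[C@H](OCc3ccc(OC)cc3)/C=C(C)/C1 | intermediate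
19 | thirteen-membered ether with free C5 alcohol | O1CC(O)[C@@H](C)CCC[C@@]2(C)OC(C)(C)O[C@H]2[C@H](OCc3ccc(OC)cc3)/C=C(C)/C1 | intermediate
20 | thirteen-membered α-allyloxy ketone (4S,8R,9S,10R), 8-O-PMB, 9,10-acetonide | O1CC(=O)[C@@H](C)CCC[C@@]2(C)OC(C)(C)O[C@H]2[C@H](OCc3ccc(OC)cc3)/C=C(C)/C1 | intermediate
21 | lithium (Z)-enolate of 20 (C5=C6, not isolated) | O1/C=C(\O[Li])[C@@H](C)CCC[C@@]2(C)OC(C)(C)O[C@H]2[C@H](OCc3ccc(OC)cc3)/C=C(C)/C1 | intermediate
22 | (4S,6S,7S,8R,9S,10R)-6-hydroxy-8-(4-methoxybenzyloxy)-9,10-(isopropylidenedioxy)germacr-11(13)-en-5-one | CC(=C)[C@H]1[C@H](O)C(=O)[C@@H](C)CCC[C@@]2(C)OC(C)(C)O[C@H]2[C@@H]1OCc3ccc(OC)cc3 | intermediate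
23 | 6-O-TBS ether of 22 | CC(=C)[C@H]1[C@H](O[Si](C)(C)C(C)(C)C)C(=O)[C@@H](C)CCC[C@@]2(C)OC(C)(C)O[C@H]2[C@@H]1OCc3ccc(OC)cc3 | intermediate
24 | C12 allylic alcohol of 23 | OCC(=C)[C@H]1[C@H](O[Si](C)(C)C(C)(C)C)C(=O)[C@@H](C)CCC[C@@]2(C)OC(C)(C)O[C@H]2[C@@H]1OCc3ccc(OC)cc3 | intermediate
25 | 8,12-diol (PMB removed) | OCC(=C)[C@H]1[C@H](O[Si](C)(C)C(C)(C)C)C(=O)[C@@H](C)CCC[C@@]2(C)OC(C)(C)O[C@H]2[C@@H]1O | intermediate
26 | hydroxy enal (C12 aldehyde, not isolated) | O=CC(=C)[C@H]1[C@H](O[Si](C)(C)C(C)(C)C)C(=O)[C@@H](C)CCC[C@@]2(C)OC(C)(C)O[C@H]2[C@@H]1O | intermediate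
27 | five-membered lactol between C12 and O8 (not isolated, both anomers) | C=C1C(O)O[C@@H]2[C@@H]1[C@H](O[Si](C)(C)C(C)(C)C)C(=O)[C@@H](C)CCC[C@@]3(C)OC(C)(C)O[C@@H]23 | intermediate
28 | 6-O-TBS-9,10-O-isopropylidene-5-oxogermacr-11(13)-en-12,8-olide | C=C1C(=O)O[C@@H]2[C@@H]1[C@H](O[Si](C)(C)C(C)(C)C)C(=O)[C@@H](C)CCC[C@@]3(C)OC(C)(C)O[C@@H]23 | intermediate
29 | 6-O-TBS-9,10-dihydroxy-5-oxogermacr-11(13)-en-12,8-olide | C=C1C(=O)O[C@@H]2[C@@H]1[C@H](O[Si](C)(C)C(C)(C)C)C(=O)[C@@H](C)CCC[C@@](C)(O)[C@H]2O | intermediate
30 | 6-O-TBS ether of the target | C=C1C(=O)O[C@@H]2[C@@H]1[C@H](O[Si](C)(C)C(C)(C)C)C(=O)[C@@H](C)CCC[C@@](C)(O)[C@H]2OC(=O)CC(C)C | intermediate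
31 | CNP0240128.1, (4S,6S,7S,8R,9S,10R)-6,10-dihydroxy-9-(3-methylbutanoyloxy)-5-oxogermacr-11(13)-en-12,8-olide | C=C1C(=O)O[C@@H]2[C@@H]1[C@H](O)C(=O)[C@@H](C)CCC[C@@](C)(O)[C@H]2OC(=O)CC(C)C | target

Total step count: 22. Longest linear sequence: 21 steps (4 → 31, steps 2–22); step 1 is a one-step side branch.

Steps most likely to fail

Step 15 (the step labelled as a new method). What may go wrong: the enolate may shift in the [3,3] sense onto C5, may rearrange so slowly that proton exchange erodes C4, or may add to the wrong alkene face. The fallback makes the same C6–C7 bond and the ten-membered ring by an allylmetal addition, which is known chemistry. It sets out from 17. Dess–Martin oxidation of the primary alcohol gives the α-alkoxy aldehyde F1. CrCl2 (divalent chromium, excess) with NaI (cat.) in THF at high dilution converts the allylic chloride into an allylchromium species that adds through C7 to the aldehyde (intramolecular Nozaki–Hiyama allylation, a known closure of ten-membered carbocycles). This should give the ten-membered homoallylic alcohol F2, the anti C6/C7 relationship being the normal outcome of such additions; the C5 epimers would be separated here or avoided by running step 3 with a chiral ligand. t-BuMe2SiOTf and 2,6-lutidine then give the silyl ether F3, DDQ removes the 3,4-dimethoxybenzyl group to give the C5 alcohol F4, and Dess–Martin oxidation gives 23, where the route is rejoined; steps 12 to 16 are bypassed.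

Step 12. What may go wrong: oligomerisation or elimination of the allylic chloride may outrun the entropically costly closure of the thirteen-membered ring. The fallback closes the same ring through the alkene and not through the ether bond. It sets out from 13. i-Bu2AlH opens the arylidene acetal to the primary C6 alcohol F5, and NaH with 3-bromo-2-methylpropene gives the methallyl ether F6. Ring-closing metathesis (second-generation Hoveyda–Grubbs catalyst, toluene, 80 °C, high dilution) then forms the C7=C11 bond and should give 18, where the route is rejoined; steps 9 to 12 are bypassed. The E/Z outcome of this trisubstituted macrocyclic alkene cannot be predicted, and any Z isomer would have to be removed, which is why this is only the fallback.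

Step 9. What may go wrong: metathesis at the hindered alkene next to the C8 ether may be slow, with catalyst decomposition and self-reaction of methacrolein taking over. The fallback builds the enal by carbonyl olefination. It sets out from 13. Lemieux–Johnson cleavage of the vinyl group (OsO4 cat., NaIO4, 2,6-lutidine, dioxane–H2O) gives the α-alkoxy aldehyde F7, and a Wittig reaction with the stabilised ylide Ph3P=C(CH3)CHO in toluene at 80 °C should give the E enal 15, where the route is rejoined.

Further compounds
F1 | step 15 | C6 aldehyde from 17 (5-O-DMB, C13 chloride) | O=CC(OCc1ccc(OC)c(OC)c1)[C@@H](C)CCC[C@@]2(C)OC(C)(C)O[C@H]2[C@H](OCc3ccc(OC)cc3)/C=C(\C)CCl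
F2 | step 15 | ten-membered homoallylic alcohol (6-OH, 7-isopropenyl, 5-O-DMB, 8-O-PMB, 9,10-acetonide) | CC(=C)[C@H]1[C@H](O)C(OCc4ccc(OC)c(OC)c4)[C@@H](C)CCC[C@@]2(C)OC(C)(C)O[C@H]2[C@@H]1OCc3ccc(OC)cc3
F3 | step 15 | 6-O-TBS ether of F2 | CC(=C)[C@H]1[C@H](O[Si](C)(C)C(C)(C)C)C(OCc4ccc(OC)c(OC)c4)[C@@H](C)CCC[C@@]2(C)OC(C)(C)O[C@H]2[C@@H]1OCc3ccc(OC)cc3
F4 | step 15 | C5 alcohol from F3 | CC(=C)[C@H]1[C@H](O[Si](C)(C)C(C)(C)C)C(O)[C@@H](C)CCC[C@@]2(C)OC(C)(C)O[C@H]2[C@@H]1OCc3ccc(OC)cc3
F5 | step 12 | primary C6 alcohol from reductive opening of 13 (5-O-DMB, C7 vinyl) | OCC(OCc1ccc(OC)c(OC)c1)[C@@H](C)CCC[C@@]2(C)OC(C)(C)O[C@H]2[C@H](OCc3ccc(OC)cc3)C=C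
F6 | step 12 | 6-O-(2-methylallyl) ether of F5 | C=C(C)COCC(OCc1ccc(OC)c(OC)c1)[C@@H](C)CCC[C@@]2(C)OC(C)(C)O[C@H]2[C@H](OCc3ccc(OC)cc3)C=C
F7 | step 9 | C7 aldehyde from oxidative cleavage of 13 | COc1ccc(cc1OC)C2OCC(O2)[C@@H](C)CCC[C@@]5(C)OC(C)(C)O[C@H]5[C@H](OCc3ccc(OC)cc3)C=O
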